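**Plan**

- Numbering follows the hydroxy acid chain: C1 is the lactone carbonyl carbon, C2 to C29 are CH2 groups, C30 is the OCH2 carbon. The only ring is the 31-membered oxacycle (O, C1 to C30).
- Retrosynthetic cuts: first the ring bond C7–C8 (CH2–CH2), then the ester bond O–C1, then C18–C19 in the alcohol arm. This leaves a C7 bromo acid, a C12 bromo alcohol and a C11 bromoalkene, all commercial.
- Forward order: C18–C19 by copper-catalysed Grignard coupling (C11 + C12 gives the C23 alkenol), O–C1 by esterification, bromide to iodide exchange at C7, then one-pot hydroboration of C8=C9 and palladium-mediated sp3–sp3 coupling C7–C8, which closes the ring.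
- Enabling feature: the ring carries a single functional group, the ester O–C1(=O), among 29 unactivated CH2 groups. The ester is inert to 9-BBN and to zerovalent palladium with phosphate, so it can tether an electrophilic C7–I arm to a nucleophilic C8–B arm, and the strain-free 31-membered ring costs entropy only.
- The two activating groups (iodine on C7, boron on C8) both leave in the ring-closing event, so no helper remains to be removed. The target has no stereocentre and no double bond, so no stereochemistry has to be set.

Key step: step 4

**Route**

Step 1
Reactants: 1 11-bromoundec-1-ene; 2 12-bromododecan-1-ol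
Product: 5 tricos-22-en-1-ol, via Grignard reagent 3 (not isolated), via magnesium alkoxide 4 (not isolated)
Conditions: 1 (2.3 equiv), Mg, THF, 40 °C; then 2 (1 equiv), THF, −10 °C; then Li2CuCl4 (3 mol%), −10 °C to rt; aq NH4Cl
Reagents that add atoms: none
Why: Copper-catalysed sp3–sp3 cross-coupling of a Grignard reagent with a primary alkyl bromide (Kochi coupling, Li2CuCl4): the first equivalent of 3 turns the hydroxyl group of 2 into the inert alkoxide 4, the second displaces the primary bromide through an alkylcuprate, and the terminal alkene does not react.

Step 2
Reactants: 5 tricos-22-en-1-ol; 6 7-bromoheptanoic acid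
Product: 7 tricos-22-en-1-yl 7-bromoheptanoate
Conditions: EDC·HCl (1.3 equiv), DMAP (0.1 equiv), CH2Cl2, 0 °C to rt
Reagents that add atoms: none
Why: Steglich-type carbodiimide esterification: EDC activates acid 6 as its O-acylisourea and DMAP relays the acyl group to the unhindered primary alcohol, while the primary bromide and the terminal alkene are inert at room temperature.

Step 3
Reactants: 7 tricos-22-en-1-yl 7-bromoheptanoate
Product: 8 tricos-22-en-1-yl 7-iodoheptanoate
Conditions: NaI (3 equiv), acetone, reflux
Reagents that add atoms: sodium iodide [Na+].[I-]
Why: Finkelstein reaction: SN2 halide exchange at the primary C7 carbon, driven by precipitation of NaBr from acetone, installs the iodide, which should undergo oxidative addition to zerovalent palladium much faster than the bromide, as the dilute key step requires.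

Step 4
Reactants: 8 tricos-22-en-1-yl 7-iodoheptanoate
Product: 10 oxacyclohentriacontan-2-one (triacontan-30-olide), via alkylborane 9 (not isolated)
Conditions: 9-BBN dimer (0.52 equiv), THF, 0 °C to rt; then syringe-pump addition over 12 h to Pd(PCy3)2 (15 mol%), K3PO4·H2O (3 equiv), THF, rt, final concentration 2 mM, argon
Reagents that add atoms: none
Why: Proposed new method: 9-BBN should add anti-Markovnikov to the terminal C8=C9 alkene of 8 and place boron on C8 without touching the ester or the primary iodide; zerovalent palladium then inserts into the C7–I bond by an SN2-type oxidative addition, the hydroxide-activated borate at the other end of the same chain transmetalates through a Pd–O–B bridge, and reductive elimination forms C7–C8. The closest known reaction types are the intermolecular alkyl–alkyl Suzuki–Miyaura coupling of B-alkyl-9-BBN reagents with primary alkyl halides that carry β-hydrogens (trialkylphosphine-ligated palladium, K3PO4·H2O, ester-tolerant) and the B-alkyl Suzuki–Miyaura macrocyclisation onto alkenyl iodides; their union, a ring closure onto an sp3 electrophile, has not been shown. The one ring closed is the 31-membered lactone, formally a 31-exo-tet closure that proceeds by reductive elimination from a 32-membered palladacycle; the ring is strain-free, so the cost is entropic only, and no stereocentre is formed. The step needs cyclisation to beat head-to-tail oligomerisation, which the slow addition should secure because the tethered borate then competes only with sub-millimolar external borate, and it needs C–C coupling to beat β-hydride elimination, which the two bulky PCy3 ligands should secure by leaving the alkylpalladium iodide no vacant cis site while it waits for transmetalation. Iodide is used in place of bromide because oxidative addition is the only step that is bimolecular in catalyst and substrate and must stay fast at millimolar concentration.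

**Compound list**

1 | 11-bromoundec-1-ene | C=CCCCCCCCCCBr | starting material
2 | 12-bromododecan-1-ol | OCCCCCCCCCCCCBr | starting material
3 | undec-10-en-1-ylmagnesium bromide | C=CCCCCCCCCC[Mg]Br | intermediate
4 | bromomagnesium 12-bromododecan-1-olate | BrCCCCCCCCCCCCO[Mg]Br | intermediate
5 | tricos-22-en-1-ol | C=CCCCCCCCCCCCCCCCCCCCCCO | intermediate
6 | 7-bromoheptanoic acid | OC(=O)CCCCCCBr | starting material
7 | tricos-22-en-1-yl 7-bromoheptanoate | BrCCCCCCC(=O)OCCCCCCCCCCCCCCCCCCCCCC=C | intermediate
8 | tricos-22-en-1-yl 7-iodoheptanoate | ICCCCCCC(=O)OCCCCCCCCCCCCCCCCCCCCCC=C | intermediate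
9 | 23-(9-borabicyclo[3.3.1]nonan-9-yl)tricosyl 7-iodoheptanoate | ICCCCCCC(=O)OCCCCCCCCCCCCCCCCCCCCCCCB1C2CCCC1CCC2 | intermediate
10 | oxacyclohentriacontan-2-one (triacontan-30-olide) | O=C1CCCCCCCCCCCCCCCCCCCCCCCCCCCCCO1 | target

**Totals**

Total step count: 4. Longest linear sequence: 4 steps (1 → 5 → 7 → 8 → 10).

**Steps most likely to fail**

1. Step 4 (proposed new method). Head-to-tail oligomerisation may overtake ring closure if transmetalation of the tethered borate is slow, and β-hydride elimination or protodehalogenation of the alkylpalladium iodide may compete while it waits. The fallback uses known chemistry, sets out from 2 and returns to the route at 10. Compound 2 is coupled as in step 1 (Li2CuCl4, THF, through alkoxide 4) with dodec-11-en-1-ylmagnesium bromide F1, made from commercial 12-bromododec-1-ene and Mg and used at 2.2 equiv, which should give tetracos-23-en-1-ol F2. EDC·HCl/DMAP esterification with commercial oct-7-enoic acid should give tetracos-23-en-1-yl oct-7-enoate F3. Ring-closing metathesis with second-generation Grubbs catalyst (CH2Cl2, 40 °C, 1 mM) should close the same C7–C8 linkage as an alkene, oxacyclohentriacont-8-en-2-one F4, expected as an E/Z mixture in which both isomers converge. Hydrogenation (H2, 10% Pd/C, EtOAc, rt) should then deliver 10.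

2. Step 1. Aggregation or precipitation of the magnesium alkoxide and Wurtz-type homocoupling of the Grignard reagent may leave the cross-coupling incomplete. The fallback sets out from 2 and returns at 5, replacing the free-alkoxide coupling by a protect–couple–deprotect sequence. Compound 2 with 3,4-dihydro-2H-pyran and PPTS in CH2Cl2 should give 2-[(12-bromododecyl)oxy]oxane F5. Li2CuCl4-catalysed coupling of F5 with Grignard reagent 3 (1.2 equiv, THF, −10 °C to rt) should give 2-(tricos-22-en-1-yloxy)oxane F6. Acetal cleavage with PPTS in MeOH at 50 °C should return 5.

3. Step 2. The O-acylisourea may rearrange to the unreactive N-acylurea while acylation of the poorly soluble long-chain alcohol is slow, and DMAP may be N-alkylated by the primary bromide. The fallback sets out from 5 (with 6) and returns at 7. It is a Mitsunobu esterification (PPh3, DIAD, THF, 0 °C to rt), which activates the alcohol oxygen at C30 instead of the acid and needs no acyl-transfer catalyst. No new compound arises on the way (F0).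

**Further compounds**

F1 | step 4 | dodec-11-en-1-ylmagnesium bromide | C=CCCCCCCCCCC[Mg]Br
F2 | step 4 | tetracos-23-en-1-ol | C=CCCCCCCCCCCCCCCCCCCCCCCO
F3 | step 4 | tetracos-23-en-1-yl oct-7-enoate | C=CCCCCCC(=O)OCCCCCCCCCCCCCCCCCCCCCCC=C
F4 | step 4 | oxacyclohentriacont-8-en-2-one (E/Z mixture, geometry not specified) | O=C1CCCCCC=CCCCCCCCCCCCCCCCCCCCCCCO1
F5 | step 1 | 2-[(12-bromododecyl)oxy]oxane | BrCCCCCCCCCCCCOC1CCCCO1
F6 | step 1 | 2-(tricos-22-en-1-yloxy)oxane | C=CCCCCCCCCCCCCCCCCCCCCCOC1CCCCO1
F0 | step 2 | none | none
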